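## Structural features

The target is an isoflavone: a chromen-4-one (benzo ring A fused to pyranone ring C) that carries a tetrasubstituted benzene (ring B) at C3. Ring B is fused through C4a''/C8a'' to a 2,2-dimethyl-3-hydroxydihydropyran (ring D), so rings B and D form a 2,2-dimethylchroman-3-ol bonded to C3 through C6''. Ring A has hydroxyls at C5 and C7 and the ring oxygen at C8a, a phloroglucinol pattern around C4a. Ring B has a free phenol at C5'', between the aryl–C3 bond and the benzylic C4'' methylene, and its second oxygen is the ring D ether O1''. The only stereocentre is C3'' (S), a secondary carbinol between the quaternary C2'' and C4''H2; it has no neighbouring stereocentre and must be set by reagent control. Fragile sites are C2 of the chromone (alkoxide or hydroxide adds there and can open ring C), the reducible C2=C3 bond, the tertiary alkyl aryl ether O1''–C2'' with its β-hydroxyl (acid-induced ionisation or dehydration), and the electron-rich ring B. The difficulty is regiochemical: a 1,2,3,4-tetrasubstituted ring B with the pyran fused on the correct side, four hydroxyls of different kinds, and a C3–aryl bond next to an ortho oxygen. The key step uses the fact that C5, C7 and C8a are each ortho or para to the C4 carbonyl on C4a. They therefore map onto the three C–F carbons of a 2,4,6-trifluorobenzoyl group: C8a–F is displaced intramolecularly by O1 when ring C closes, and C5–F and C7–F are exchanged for oxygen afterwards.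

## Logic of the disconnections

20 ⇒ 19. The four O–CH2Ph bonds (O5, O7, O5'', O3'') are cut. One neutral hydrogenolysis then unmasks every hydroxyl, so the free polyphenol never meets acid or base. The forward step must stop before C2=C3 is saturated.

19 ⇒ 17. The C5–O and C7–O bonds are cut back to C–F. Both carbons are activated by the C4 carbonyl, so oxygen can enter by addition–elimination, and ring A then comes from a symmetric trifluoroarene with no phenol differentiation. The forward step needs two displacements by benzyl oxide (through 18) without lasting attack at C2.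

17 ⇒ 14 + 15 (key disconnection). The C2–C3 and O1–C8a bonds are cut; C2 and O1 both come from the formyl group of 15. Ring C disappears and the problem becomes a deoxybenzoin-type ketone. The forward step requires enolate 16 to close through oxygen onto an ortho C–F carbon, and the alkoxide released must be harmless, which is why 15 is a benzyl ester.

14 ⇒ 13 ⇒ 10 + 11. The ketone is traced to the carbinol, and the bond between the carbinol carbon and the fluorinated ring is cut to give aldehyde 10 and aryllithium 12, made from 11. All three C–H bonds of 11 are equivalent, so lithiation is unambiguous. The forward steps need low temperature (12 loses LiF when warm), addition faster than enolisation of 10, and a non-basic oxidant.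

10 ⇒ 9. The aldehyde is masked as a methyl enol ether. This form is inert to hydride and to NaH, so the homologated carbon can be carried through the two preceding operations. The forward step is a mild acid hydrolysis that spares the benzyl and chroman ethers.

9 ⇒ 8. The O3''–CH2Ph bond is cut. The carbinol must be masked before the organolithium, the oxidant and the key step, and benzyl adds no extra deprotection step. The forward step alkylates a hindered secondary alkoxide.

8 ⇒ 7. The C4''–H bond is cut back to the C4''–O bond of an oxirane. This turns the isolated carbinol stereocentre into a product of alkene epoxidation. The forward step needs hydride attack at the benzylic C4'' only, with the C3''–O bond untouched.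

7 ⇒ 6. The enol ether C=C bond is cut (Wittig) back to the aryl aldehyde. It is the only C–C bond needed between ring B and the bridge carbon. The ylide must tolerate the epoxide.

6 ⇒ 5. The C3''–O and C4''–O bonds of the oxirane are cut. A cis, aryl-conjugated 2,2-dimethylchromene alkene is the best substrate class for catalyst-controlled oxygen transfer, and C3'' is set early on a cheap intermediate. The forward step needs high face selectivity and an aldehyde that survives the oxidant.

5 ⇒ 4. The O5''–CH2Ph bond is cut. The phenol must be masked before the oxidation catalyst and all later basic steps.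

4 ⇒ 1 + 2. The C4''–C4a'' and O1''–C2'' bonds are cut (through 3). One step builds ring D with its gem-dimethyl group and the alkene needed for the stereocentre. The formyl group of 1 fixes the regiochemistry by hydrogen-bonding its ortho hydroxyl, and it is also the handle for the bridge to ring A. The forward step needs condensation at the carbon between the two oxygens.

## Other disconnections considered

Alternative 1: The C3''–O and C4''–O bonds are made last. The achiral tribenzylated pyrano-isoflavone A1 would be epoxidised with (S,S)-N,N'-bis(3,5-di-tert-butylsalicylidene)-1,2-cyclohexanediaminomanganese chloride (trivalent manganese), NaOCl and 4-phenylpyridine N-oxide to give A2. Reductive opening at C4'' and debenzylation would follow.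
- In favour: every earlier step is free of stereochemical concern, O3'' never needs a protecting group, and hydrogenolysis of the benzylic C4''–O bond could in principle be merged with the final debenzylation.
- Step economy: A1 could be reached by the same fluoride-displacement chemistry with steps 3, 5 and 6 left out, so this plan is about two steps shorter. On step count it is the better plan.
- Stereocontrol: the stereo-determining event is the same reaction class as step 3 of the chosen route, so the two are equal in principle.
- Against: the oxidation falls on the most valuable intermediate, and the enantiomeric purity is fixed two steps from the end with little chance to upgrade it. Hydride reagents cannot open A2 because the chromone is reducible, which leaves only hydrogenolysis. On an electron-rich benzylic epoxide that may compete with palladium-induced isomerisation to a chromanone (which erases C3'') and with saturation of C2=C3.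
- Why the chosen plan is kept: it sets C3'' at step 3 on the small aldehyde 5, opens the epoxide with hydride before any chromone exists, and allows purification at 6 or 8.

Alternative 2: Ring B is built by a Danheiser benzannulation. Irradiation of the chromonyl diazo enone A3 causes a Wolff rearrangement; its 1,2-shift already joins C5' to C6'. The resulting ketene combines with the siloxyalkyne A4 by [2+2] cycloaddition, 4π ring opening and 6π electrocyclisation, forming C2'–C3', C4'–C5' and C1'–C2' to give phenol A5.
- In favour: high convergence, ring B substitution fixed by the mechanism, and the two ring B oxygens arrive differentiated (free hydroxyl at C2', silyl ether at C4').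
- Stereocontrol: the stereocentre would come from asymmetric dihydroxylation of a trisubstituted prenyl alkene, which is equal in reliability to the chromene epoxidation.
- Against: the chromone absorbs in the same region as the diazo ketone and is photoreactive. A3 requires diazomethane-type chemistry on a Michael-acceptor enone. A4 is a multistep, sensitive ynol ether.
- After A5: ring D is still open. Its closure needs protection of the C2' hydroxyl, desilylation, and etherification of the C4' oxygen at the tertiary carbon. That etherification must be SN1-type to keep the C3'' configuration, since a route through an epoxide would invert it.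
- Comparison: the chosen plan gets rings B and D in one step from 1 and 2. Alternative 2 is better in convergence but clearly worse in step count and in operational risk.

Alternative 3: Ring C is closed by a [4+2] annulation. Thermolysis or photolysis of benzodioxinone A6 releases an ortho-quinoid ketene that combines with the pyrrolidine enamine A7. A7 derives from an arylacetaldehyde of the same type as 10, with a silyl group in place of benzyl at O3''. The C3–C4 and O1–C2 bonds form and, after loss of the secondary amine, A8 results.
- In favour: ring A arrives fully oxygenated, so the fluoride exchange (step 11) is not needed and the route is one step shorter after the annulation (better). The conditions are base-free, which is better for the chromone C2 position. The front end up to the arylacetaldehyde is shared with the chosen route (equal).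
- Against: the amine expelled on aromatisation is a fast ketene trap, so part of A6 would be consumed as an amide unless it is used in excess. [2+2] addition and simple C-acylation may compete with the [4+2] mode. Enamines of α-aryl acetaldehydes are sensitive. A6 brings back the selective protection of a phloroglucinol acid, which the trifluoroarene avoids.
- Comparison: the chosen Claisen and addition–elimination sequence has the firmer mechanistic footing and is preferred for that reason.

Key step: step 10

Remarks on the chemistry:
- Chroman atoms are double-primed (O1''–C8a'') and chromone atoms are unprimed.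
- Assumption: the (S,S) manganese salen chloride gives the (3S,4S)-epoxide, as is general for 2,2-dimethylchromenes. If the sense were opposite for 5, the (R,R) complex would be used with no other change.
- Hydride opening at C4'' leaves the C3'' descriptor unchanged, because the ranking O > C2'' > C4'' > H holds in both 7 and 8.
- Enol ethers 7–9 are carried as E/Z mixtures and carbinol 13 as both epimers; both elements are erased in steps 7 and 9.
- The constitution and the (S) descriptor of 14 and 17 agree atom by atom with 20, so no structural correction is needed.
- Benzyl formate is used as the formyl donor in place of an alkyl formate. The alkoxide released in the Claisen step is then benzyl oxide, which can only install the ether that step 11 introduces anyway.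

## Route

Step 1
Reactants: 1 2,4-dihydroxybenzaldehyde; 2 3-methylbut-2-enal
Product: 4 5-hydroxy-2,2-dimethyl-2H-chromene-6-carbaldehyde, via ortho-quinone methide dienone 3 (not isolated)
Conditions: pyridine, 140 °C, sealed tube
Reagents that add atoms: none
Why: Base-mediated aldol-type condensation of the enal at the carbon between the two oxygens, dehydration to 3 and oxa-6π electrocyclisation (chromenylation of a resorcinol). The 2-hydroxyl is held in a hydrogen bond to the formyl group, so the 4-oxygen closes the pyran and the angular 5-hydroxychromene should result.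

Step 2
Reactants: 4 5-hydroxy-2,2-dimethyl-2H-chromene-6-carbaldehyde
Product: 5 5-(benzyloxy)-2,2-dimethyl-2H-chromene-6-carbaldehyde
Conditions: BnBr, K2CO3, DMF, 60 °C
Reagents that add atoms: benzyl bromide, BrCc1ccccc1
Why: Williamson etherification; the chelated phenol needs carbonate in warm DMF. Benzyl is chosen so that all hydroxyl masks fall together in step 12.

Step 3
Reactants: 5 5-(benzyloxy)-2,2-dimethyl-2H-chromene-6-carbaldehyde
Product: 6 (3S,4S)-5-(benzyloxy)-3,4-epoxy-2,2-dimethylchromane-6-carbaldehyde
Conditions: (S,S)-N,N'-bis(3,5-di-tert-butylsalicylidene)-1,2-cyclohexanediaminomanganese chloride (4 mol%), 4-phenylpyridine N-oxide (0.2 equiv), aq. NaOCl (pH 11.3, Na2HPO4), CH2Cl2, 0 °C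
Reagents that add atoms: sodium hypochlorite (NaOCl), [Na+].[O-]Cl
Why: Jacobsen–Katsuki epoxidation: the oxo species (pentavalent manganese) formed from the trivalent manganese complex transfers oxygen to the cis, aryl-conjugated alkene by side-on approach, and 2,2-dimethylchromenes are the best substrate class. The (S,S) ligand should give the (3S,4S)-epoxide, which fixes C3'' (C4'' is removed in step 5). The aryl aldehyde should be inert to buffered hypochlorite in the two-phase system at 0 °C.

Step 4
Reactants: 6 (3S,4S)-5-(benzyloxy)-3,4-epoxy-2,2-dimethylchromane-6-carbaldehyde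
Product: 7 (3S,4S)-5-(benzyloxy)-3,4-epoxy-6-(2-methoxyethenyl)-2,2-dimethylchromane (E/Z mixture)
Conditions: Ph3P(CH2OMe)Cl, KOtBu, THF, 0 °C → rt
Reagents that add atoms: (methoxymethyl)triphenylphosphonium chloride, COC[P+](c1ccccc1)(c1ccccc1)c1ccccc1.[Cl-]
Why: Wittig methoxymethylenation of a non-enolisable aldehyde gives the one-carbon homologue masked as an enol ether. The epoxide tolerates the ylide and KOtBu, and the alkene geometry is irrelevant.

Step 5
Reactants: 7 (3S,4S)-5-(benzyloxy)-3,4-epoxy-6-(2-methoxyethenyl)-2,2-dimethylchromane
Product: 8 (3S)-5-(benzyloxy)-6-(2-methoxyethenyl)-2,2-dimethylchroman-3-ol (E/Z mixture)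
Conditions: LiAlH4, THF, 0 °C → rt; then H2O, aq. NaOH
Reagents that add atoms: none
Why: SN2 hydride opening of the epoxide at the benzylic C4'', the only epoxide carbon not shielded by the adjacent quaternary C2''. The C3''–O bond is untouched, so the (S) configuration is carried over. The enol ether and the benzyl ether are inert to LiAlH4.

Step 6
Reactants: 8 (3S)-5-(benzyloxy)-6-(2-methoxyethenyl)-2,2-dimethylchroman-3-ol
Product: 9 (3S)-3,5-bis(benzyloxy)-6-(2-methoxyethenyl)-2,2-dimethylchromane (E/Z mixture)
Conditions: NaH, BnBr, Bu4NI (cat.), THF–DMF, 0 °C → rt
Reagents that add atoms: benzyl bromide, BrCc1ccccc1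
Why: Williamson benzylation of the hindered secondary alkoxide with iodide catalysis. It masks the carbinol against the aryllithium, the oxidant and NaH of later steps; the enol ether is stable to base.

Step 7
Reactants: 9 (3S)-3,5-bis(benzyloxy)-6-(2-methoxyethenyl)-2,2-dimethylchromane
Product: 10 2-[(3S)-3,5-bis(benzyloxy)-2,2-dimethylchroman-6-yl]acetaldehyde
Conditions: 3 M aq. HCl, THF, 40 °C; used crude
Reagents that add atoms: water, O
Why: Acid hydrolysis of the enol ether through the oxocarbenium ion and hemiacetal. Dilute acid should leave the benzyl ethers and the chroman ether intact. The α-aryl acetaldehyde is taken on without chromatography because it enolises and oxidises easily.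

Step 8
Reactants: 10 2-[(3S)-3,5-bis(benzyloxy)-2,2-dimethylchroman-6-yl]acetaldehyde; 11 1,3,5-trifluorobenzene
Product: 13 2-[(3S)-3,5-bis(benzyloxy)-2,2-dimethylchroman-6-yl]-1-(2,4,6-trifluorophenyl)ethan-1-ol (both carbinol epimers), via 2,4,6-trifluorophenyllithium 12 (not isolated)
Conditions: 11, n-BuLi, THF, −78 °C; then 10, −78 °C; aq. NH4Cl
Reagents that add atoms: none
Why: Directed lithiation of 11 between two fluorines gives 12, which is kept at −78 °C to avoid loss of LiF, and which adds 1,2 to the aldehyde. The carbanion is stabilised by two ortho fluorines and is a weak base, which favours addition over enolisation. The new carbinol centre is uncontrolled and is erased in step 9.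

Step 9
Reactants: 13 2-[(3S)-3,5-bis(benzyloxy)-2,2-dimethylchroman-6-yl]-1-(2,4,6-trifluorophenyl)ethan-1-ol
Product: 14 2-[(3S)-3,5-bis(benzyloxy)-2,2-dimethylchroman-6-yl]-1-(2,4,6-trifluorophenyl)ethan-1-one
Conditions: Dess–Martin periodinane, NaHCO3, CH2Cl2, 0 °C → rt
Reagents that add atoms: none
Why: Dess–Martin oxidation of a secondary alcohol under buffered, non-basic conditions. The doubly activated methylene is not enolised and the fluoroarene is untouched.

Step 10
Reactants: 14 2-[(3S)-3,5-bis(benzyloxy)-2,2-dimethylchroman-6-yl]-1-(2,4,6-trifluorophenyl)ethan-1-one; 15 benzyl formate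
Product: 17 3-[(3S)-3,5-bis(benzyloxy)-2,2-dimethylchroman-6-yl]-5,7-difluorochromen-4-one, via sodium formyl-ketone enolate 16 (not isolated)
Conditions: NaH (2.5 equiv), 15 (3 equiv), THF, 0 °C → 50 °C; aq. NH4Cl
Reagents that add atoms: none
Why: NaH converts 14 into its benzylic enolate, which is C-formylated by 15 in a crossed Claisen condensation (C2–C3 bond); deprotonation of the β-ketoaldehyde to 16 drives the equilibrium. The formyl-derived enolate oxygen of 16 then adds to an ortho C–F carbon of the trifluorobenzoyl ring; the Meisenheimer adduct is stabilised by the ketone through C4a and by the two remaining fluorines, and loss of fluoride forms O1–C8a. The closest known reaction types are the cycloaracylation of ortho-fluoroaroyl β-dicarbonyl compounds (the oxygen analogue of the ring closure used for quinolone antibacterials) and the formate-based isoflavone synthesis from deoxybenzoins. Ring C closes by a six-membered addition–elimination at an sp2 carbon: 6-endo-trig when counted on the C4a=C8a bond that relays charge to the carbonyl, 6-exo-trig when counted on the C8=C8a Kekulé bond, and favourable in either description. No stereocentre is formed, and C3'' is remote and not epimerisable. The step needs oxygen rather than carbon cyclisation and ortho rather than para displacement: carbon attack would need a four-membered ring, the para fluoride is out of reach, and the two ortho fluorides are equivalent by symmetry. Benzyl formate is used so that the alkoxide set free is benzyl oxide; if it displaces a fluoride of 17, it only anticipates step 11 and installs no ether that cannot be removed.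

Step 11
Reactants: 17 3-[(3S)-3,5-bis(benzyloxy)-2,2-dimethylchroman-6-yl]-5,7-difluorochromen-4-one
Product: 19 5,7-bis(benzyloxy)-3-[(3S)-3,5-bis(benzyloxy)-2,2-dimethylchroman-6-yl]chromen-4-one, via 7-benzyloxy-5-fluoro isoflavone 18 (not isolated)
Conditions: BnOH, NaH (4 equiv each, premixed), THF, 0 °C → 60 °C, anhydrous
Reagents that add atoms: benzyl alcohol, OCc1ccccc1
Why: Two consecutive nucleophilic aromatic substitutions: C7 (para to the carbonyl, unhindered) should react first, then C5 (ortho to the carbonyl, helped by sodium coordination to the C4 oxygen). The first benzyloxy group deactivates the ring, hence the warming. Under anhydrous conditions any addition of benzyl oxide at C2 is reversible.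

Step 12
Reactants: 19 5,7-bis(benzyloxy)-3-[(3S)-3,5-bis(benzyloxy)-2,2-dimethylchroman-6-yl]chromen-4-one
Product: 20 5,7-dihydroxy-3-[(3S)-3,5-dihydroxy-2,2-dimethylchroman-6-yl]chromen-4-one
Conditions: H2 (1 atm), Pd/C (10% palladium metal on carbon), EtOAc–MeOH, rt
Reagents that add atoms: none
Why: Hydrogenolysis of three aryl benzyl ethers and one secondary alkyl benzyl ether. No bond to C3'' is cleaved, so the stereocentre is untouched. The reaction is stopped at full debenzylation to spare the C2=C3 bond.

## Compound list

1 | 2,4-dihydroxybenzaldehyde | O=Cc1ccc(O)cc1O | starting material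
2 | 3-methylbut-2-enal | CC(C)=CC=O | starting material
3 | 2-hydroxy-3-(3-methylbut-2-en-1-ylidene)-4-oxocyclohexa-1,5-diene-1-carbaldehyde (ortho-quinone methide) | CC(C)=CC=C1C(=O)C=CC(C=O)=C1O | intermediate (not isolated)
4 | 5-hydroxy-2,2-dimethyl-2H-chromene-6-carbaldehyde | CC1(C)C=Cc2c(O1)ccc(C=O)c2O | intermediate
5 | 5-(benzyloxy)-2,2-dimethyl-2H-chromene-6-carbaldehyde | CC1(C)C=Cc2c(O1)ccc(C=O)c2OCc1ccccc1 | intermediate
6 | (3S,4S)-5-(benzyloxy)-3,4-epoxy-2,2-dimethylchromane-6-carbaldehyde | CC1(C)Oc2ccc(C=O)c(OCc3ccccc3)c2[C@@H]4O[C@H]14 | intermediate
7 | (3S,4S)-5-(benzyloxy)-3,4-epoxy-6-(2-methoxyethenyl)-2,2-dimethylchromane (E/Z mixture) | CC1(C)Oc2ccc(C=COC)c(OCc3ccccc3)c2[C@@H]4O[C@H]14 | intermediate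
8 | (3S)-5-(benzyloxy)-6-(2-methoxyethenyl)-2,2-dimethylchroman-3-ol (E/Z mixture) | CC1(C)Oc2ccc(C=COC)c(OCc3ccccc3)c2C[C@@H]1O | intermediate
9 | (3S)-3,5-bis(benzyloxy)-6-(2-methoxyethenyl)-2,2-dimethylchromane (E/Z mixture) | CC1(C)Oc2ccc(C=COC)c(OCc3ccccc3)c2C[C@@H]1OCc1ccccc1 | intermediate
10 | 2-[(3S)-3,5-bis(benzyloxy)-2,2-dimethylchroman-6-yl]acetaldehyde | CC1(C)Oc2ccc(CC=O)c(OCc3ccccc3)c2C[C@@H]1OCc1ccccc1 | intermediate
11 | 1,3,5-trifluorobenzene | Fc1cc(F)cc(F)c1 | starting material
12 | 2,4,6-trifluorophenyllithium | [Li]c1c(F)cc(F)cc1F | intermediate (not isolated)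
13 | 2-[(3S)-3,5-bis(benzyloxy)-2,2-dimethylchroman-6-yl]-1-(2,4,6-trifluorophenyl)ethan-1-ol (both carbinol epimers) | CC1(C)Oc2ccc(CC(O)c3c(F)cc(F)cc3F)c(OCc3ccccc3)c2C[C@@H]1OCc1ccccc1 | intermediate
14 | 2-[(3S)-3,5-bis(benzyloxy)-2,2-dimethylchroman-6-yl]-1-(2,4,6-trifluorophenyl)ethan-1-one | CC1(C)Oc2ccc(CC(=O)c3c(F)cc(F)cc3F)c(OCc3ccccc3)c2C[C@@H]1OCc1ccccc1 | intermediate
15 | benzyl formate | O=COCc1ccccc1 | starting material
16 | sodium 2-[(3S)-3,5-bis(benzyloxy)-2,2-dimethylchroman-6-yl]-3-oxo-3-(2,4,6-trifluorophenyl)prop-1-en-1-olate | CC1(C)Oc2ccc(C(=C[O-])C(=O)c3c(F)cc(F)cc3F)c(OCc3ccccc3)c2C[C@@H]1OCc1ccccc1.[Na+] | intermediate (not isolated)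
17 | 3-[(3S)-3,5-bis(benzyloxy)-2,2-dimethylchroman-6-yl]-5,7-difluorochromen-4-one | CC1(C)Oc2ccc(-c3coc4cc(F)cc(F)c4c3=O)c(OCc3ccccc3)c2C[C@@H]1OCc1ccccc1 | intermediate
18 | 7-(benzyloxy)-3-[(3S)-3,5-bis(benzyloxy)-2,2-dimethylchroman-6-yl]-5-fluorochromen-4-one | CC1(C)Oc2ccc(-c3coc4cc(OCc5ccccc5)cc(F)c4c3=O)c(OCc3ccccc3)c2C[C@@H]1OCc1ccccc1 | intermediate (not isolated)
19 | 5,7-bis(benzyloxy)-3-[(3S)-3,5-bis(benzyloxy)-2,2-dimethylchroman-6-yl]chromen-4-one | CC1(C)Oc2ccc(-c3coc4cc(OCc5ccccc5)cc(OCc5ccccc5)c4c3=O)c(OCc3ccccc3)c2C[C@@H]1OCc1ccccc1 | intermediate
20 | 5,7-dihydroxy-3-[(3S)-3,5-dihydroxy-2,2-dimethylchroman-6-yl]chromen-4-one | CC1(C)Oc2ccc(-c3coc4cc(O)cc(O)c4c3=O)c(O)c2C[C@@H]1O | target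

## Step count and least certain steps

Total step count: 12. Longest linear sequence: 12 steps (1 → 20); 11 and 15 are bought and enter in steps 8 and 10.

Step 10 (key step). Benzyl oxide, or the enolate of a second molecule, may displace the exposed para fluoride intermolecularly before the ring closes. Ring closure may also be slow because 16 is a stabilised, chelated enolate, and deformylation by retro-Claisen cleavage may occur on work-up. The fallback sets out from 14 and separates the two bond formations without any alkoxide. Heating 14 with N,N-dimethylformamide dimethyl acetal in toluene should give 2-[(3S)-3,5-bis(benzyloxy)-2,2-dimethylchroman-6-yl]-3-(dimethylamino)-1-(2,4,6-trifluorophenyl)prop-2-en-1-one F1. Mild aqueous acid (aq. HCl, THF, rt) should hydrolyse it to 2-[(3S)-3,5-bis(benzyloxy)-2,2-dimethylchroman-6-yl]-3-hydroxy-1-(2,4,6-trifluorophenyl)prop-2-en-1-one F2. K2CO3 in MeCN (rt → 60 °C) should then close ring C by the same intramolecular fluoride displacement. The fallback comes back to the route at 17.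

Step 3. Face selectivity may be incomplete because the benzyloxy group peri to C4'' disturbs the side-on approach. Turnover may be slow on a chromene deactivated by the formyl group, and the epoxide may partly open on silica. The fallback sets out from 8 of insufficient enantiomeric purity. Acylation with (1S,4R)-camphanic chloride (pyridine, DMAP, CH2Cl2) should give (3S)-5-(benzyloxy)-6-(2-methoxyethenyl)-2,2-dimethylchroman-3-yl (1S,4R)-4,7,7-trimethyl-3-oxo-2-oxabicyclo[2.2.1]heptane-1-carboxylate F3. Its major diastereomer is purified by crystallisation or chromatography, and saponification (KOH, MeOH–H2O) returns the alcohol. The fallback comes back to the route at 8, now enantiopure.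

Step 5. Aluminium-assisted ionisation at C4'' with a 1,2-hydride shift would give a chroman-3-one, which is then reduced without stereocontrol and lowers the enantiomeric purity. Hydride attack may also be slow because the peri benzyloxy group shields C4''. The fallback sets out from 7 and uses a radical opening in place of the polar one. Cp2TiCl (trivalent titanium, made from Cp2TiCl2 and zinc dust) with 1,4-cyclohexadiene in THF should cleave the C4''–O bond homolytically to the benzylic radical, which takes up a hydrogen atom. No new compound arises (F0). The fallback comes back to the route at 8.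

Step 8. The aryllithium may enolise the α-aryl aldehyde, giving back 10 or aldol products. 12 may lose LiF to an aryne if the temperature rises, and 10 may degrade on handling. The fallback sets out from 10 and changes the oxidation level of the electrophile. Pinnick oxidation (NaClO2, NaH2PO4, 2-methylbut-2-ene, t-BuOH–H2O) should give 2-[(3S)-3,5-bis(benzyloxy)-2,2-dimethylchroman-6-yl]acetic acid F4. Coupling with N,O-dimethylhydroxylamine hydrochloride (EDC·HCl, iPr2NEt, CH2Cl2) should give 2-[(3S)-3,5-bis(benzyloxy)-2,2-dimethylchroman-6-yl]-N-methoxy-N-methylacetamide F5. Addition of 12 at −78 °C should then give the ketone directly through the chelated tetrahedral adduct, which removes 13 and step 9. The fallback comes back to the route at 14.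

Step 11. Benzyl oxide may add at C2 and open ring C, which becomes irreversible deformylation if moisture is present. The second displacement may also stall once the first benzyloxy group has deactivated ring A. The fallback sets out from 17 and uses a different nucleophile for the second site. One equivalent of BnONa in THF (0 °C → rt) should stop at 18, which is isolated here. Acetohydroxamic acid with K2CO3 in DMSO (80 °C) is a weakly basic oxygen nucleophile. It should replace the carbonyl-flanked C5 fluoride and, after fragmentation of the O-aryl hydroxamate, give 7-(benzyloxy)-3-[(3S)-3,5-bis(benzyloxy)-2,2-dimethylchroman-6-yl]-5-hydroxychromen-4-one F6. Hydrogenolysis under the conditions of step 12 then removes the three benzyl groups. The fallback comes back to the route at 20.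

Step 12. The C2=C3 bond may be saturated to an isoflavanone, or the secondary alkyl benzyl ether may cleave more slowly than the aryl ethers and leave a partly protected product. The fallback sets out from 19 and uses Lewis-acid debenzylation: BCl3 with pentamethylbenzene as cation scavenger in CH2Cl2 at −78 °C, kept cold to avoid ionisation at C2''. No new compound arises (F0). The fallback comes back to the route at 20.

## Further compounds

F1 | step 10 | 2-[(3S)-3,5-bis(benzyloxy)-2,2-dimethylchroman-6-yl]-3-(dimethylamino)-1-(2,4,6-trifluorophenyl)prop-2-en-1-one | CC1(C)Oc2ccc(C(=CN(C)C)C(=O)c3c(F)cc(F)cc3F)c(OCc3ccccc3)c2C[C@@H]1OCc1ccccc1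
F2 | step 10 | 2-[(3S)-3,5-bis(benzyloxy)-2,2-dimethylchroman-6-yl]-3-hydroxy-1-(2,4,6-trifluorophenyl)prop-2-en-1-one | CC1(C)Oc2ccc(C(=CO)C(=O)c3c(F)cc(F)cc3F)c(OCc3ccccc3)c2C[C@@H]1OCc1ccccc1
F3 | step 3 | (3S)-5-(benzyloxy)-6-(2-methoxyethenyl)-2,2-dimethylchroman-3-yl (1S,4R)-4,7,7-trimethyl-3-oxo-2-oxabicyclo[2.2.1]heptane-1-carboxylate | CC1(C)Oc2ccc(C=COC)c(OCc3ccccc3)c2C[C@@H]1OC(=O)[C@@]12CC[C@@](C)(C(=O)O1)C2(C)C
F0 | step 5 | none | none
F4 | step 8 | 2-[(3S)-3,5-bis(benzyloxy)-2,2-dimethylchroman-6-yl]acetic acid | CC1(C)Oc2ccc(CC(=O)O)c(OCc3ccccc3)c2C[C@@H]1OCc1ccccc1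
F5 | step 8 | 2-[(3S)-3,5-bis(benzyloxy)-2,2-dimethylchroman-6-yl]-N-methoxy-N-methylacetamide | CC1(C)Oc2ccc(CC(=O)N(C)OC)c(OCc3ccccc3)c2C[C@@H]1OCc1ccccc1
F6 | step 11 | 7-(benzyloxy)-3-[(3S)-3,5-bis(benzyloxy)-2,2-dimethylchroman-6-yl]-5-hydroxychromen-4-one | CC1(C)Oc2ccc(-c3coc4cc(OCc5ccccc5)cc(O)c4c3=O)c(OCc3ccccc3)c2C[C@@H]1OCc1ccccc1
F0 | step 12 | none | none
A1 | alternative 1 | 5,7-bis(benzyloxy)-3-[5-(benzyloxy)-2,2-dimethyl-2H-chromen-6-yl]chromen-4-one | CC1(C)C=Cc2c(O1)ccc(-c3coc4cc(OCc5ccccc5)cc(OCc5ccccc5)c4c3=O)c2OCc1ccccc1
A2 | alternative 1 | 5,7-bis(benzyloxy)-3-[(3S,4S)-5-benzyloxy-3,4-epoxy-2,2-dimethylchroman-6-yl]chromen-4-one | CC1(C)Oc2ccc(-c3coc4cc(OCc5ccccc5)cc(OCc5ccccc5)c4c3=O)c(OCc3ccccc3)c2[C@@H]6O[C@H]16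
A3 | alternative 2 | (E)-4-[5,7-bis(benzyloxy)-4-oxochromen-3-yl]-1-diazobut-3-en-2-one | [N-]=[N+]=CC(=O)/C=C/c1coc2cc(OCc3ccccc3)cc(OCc3ccccc3)c2c1=O
A4 | alternative 2 | (4S)-2,2,5,5-tetramethyl-4-[3-(triisopropylsilyloxy)prop-2-yn-1-yl]-1,3-dioxolane | CC(C)[Si](OC#CC[C@@H]1OC(C)(C)OC1(C)C)(C(C)C)C(C)C
A5 | alternative 2 | 5,7-bis(benzyloxy)-3-{2-hydroxy-3-[((4S)-2,2,5,5-tetramethyl-1,3-dioxolan-4-yl)methyl]-4-(triisopropylsilyloxy)phenyl}chromen-4-one | O=c1c(-c2ccc(O[Si](C(C)C)(C(C)C)C(C)C)c(C[C@@H]3OC(C)(C)OC3(C)C)c2O)coc2cc(OCc3ccccc3)cc(OCc3ccccc3)c12
A6 | alternative 3 | 5,7-bis(benzyloxy)-2,2-dimethyl-4H-1,3-benzodioxin-4-one | CC1(C)OC(=O)c2c(OCc3ccccc3)cc(OCc3ccccc3)cc2O1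
A7 | alternative 3 | 1-{(E)-2-[(3S)-5-(benzyloxy)-3-(tert-butyldimethylsilyloxy)-2,2-dimethylchroman-6-yl]ethenyl}pyrrolidine | CC1(C)Oc2ccc(/C=C/N3CCCC3)c(OCc3ccccc3)c2C[C@@H]1O[Si](C)(C)C(C)(C)C
A8 | alternative 3 | 5,7-bis(benzyloxy)-3-[(3S)-5-benzyloxy-3-(tert-butyldimethylsilyloxy)-2,2-dimethylchroman-6-yl]chromen-4-one | CC1(C)Oc2ccc(-c3coc4cc(OCc5ccccc5)cc(OCc5ccccc5)c4c3=O)c(OCc3ccccc3)c2C[C@@H]1O[Si](C)(C)C(C)(C)C
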